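**Retrosynthetic overview**
- The target is catechin-(4α→6)-catechin-(4α→6)-epicatechin. The last operations are global hydrogenolysis (14 benzyl ethers, 2 aryl bromides) and hydroboration–oxidation of a top-unit flav-2-ene, which sets C2 and C3 anti to the C4 aryl group.
- The strategy rests on the aryl enol ether O1–C2(aryl)=C3 in ring C of the top unit. It is traced back to a 3,4-bis(benzyloxy)benzoate on the ring A phenol (ester methylenation) and closed at C2=C3 by ring-closing metathesis, so C4 is the only top-unit stereocenter needed beforehand.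
- C4 (diaryl-allyl carbon) comes from a copper-catalysed asymmetric SN2' arylation. The polarity is chosen so that the dimer is the C6 arylmagnesium (from its 6-iodide) and ring A is the cinnamyl phosphate, because the latter is regiodefined from 2,4,6-trihydroxybenzaldehyde.
- The middle–bottom 4α→6 bond comes from Lewis acid coupling of a C4-activated 8-bromo-6-iodocatechin with 8-bromoepicatechin. The C8 bromines force C6 attack and stop self-condensation; the iodide is the later metalation handle.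
- Ring order: the rings of the middle and bottom units come from (+)-catechin and (−)-epicatechin; ring C of the top unit is the only ring formed and is closed last.

Key step: step 19

Assumption: whichever antipode of the C2-symmetric NHC ligand L* delivers the drawn C4 configuration is to be selected on a model cinnamyl phosphate; 2,4,6-trihydroxybenzaldehyde and 3,4-bis(benzyloxy)benzoic acid are taken as purchased.

Abbreviation used in names: "Dim" = the residue of dimer 11 bonded through C6 of its catechin unit in place of iodine (deca-O-benzyl-8-bromocatechin-(4α→6)-8-bromoepicatechin).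

**Bottom unit**

Step 1
Reactants: 1 (−)-epicatechin
Product: 2 5,7,3',4'-tetra-O-benzyl-(−)-epicatechin [(2R,3R)-5,7-bis(benzyloxy)-2-[3,4-bis(benzyloxy)phenyl]chroman-3-ol]
Conditions: BnBr (4.4 equiv), K2CO3, DMF, 0 °C to rt
Reagents that add atoms: benzyl bromide, BrCc1ccccc1
Why: Williamson etherification with a carbonate base alkylates the four phenols only, leaving the much less acidic secondary 3-OH and both stereocenters untouched.

Step 2
Reactants: 2 5,7,3',4'-tetra-O-benzyl-(−)-epicatechin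
Product: 3 3,5,7,3',4'-penta-O-benzyl-(−)-epicatechin [(2R,3R)]
Conditions: NaH, BnBr, n-Bu4NI (cat.), DMF, 0 °C to rt
Reagents that add atoms: benzyl bromide, BrCc1ccccc1
Why: Williamson etherification of the sodium alkoxide of the 3-OH, which cannot epimerise C2 or C3.

Step 3
Reactants: 3 3,5,7,3',4'-penta-O-benzyl-(−)-epicatechin
Product: 4 8-bromo-3,5,7,3',4'-penta-O-benzyl-(−)-epicatechin [(2R,3R); bottom-unit nucleophile]
Conditions: NBS (1.05 equiv), CH2Cl2, −78 to 0 °C
Reagents that add atoms: N-bromosuccinimide, O=C1CCC(=O)N1Br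
Why: Electrophilic aromatic bromination of the phloroglucinol-type ring A occurs at C8 in preference to the more shielded C6 of 5,7-di-O-benzylflavans, and one equivalent at low temperature should stop at the monobromide.

**Middle unit**

Step 4
Reactants: 5 (+)-catechin
Product: 6 5,7,3',4'-tetra-O-benzyl-(+)-catechin [(2R,3S)]
Conditions: BnBr (4.4 equiv), K2CO3, DMF, 0 °C to rt
Reagents that add atoms: benzyl bromide, BrCc1ccccc1
Why: Williamson etherification of the four phenols with a carbonate base, as in step 1.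

Step 5
Reactants: 6 5,7,3',4'-tetra-O-benzyl-(+)-catechin
Product: 7 3,5,7,3',4'-penta-O-benzyl-(+)-catechin [(2R,3S)]
Conditions: NaH, BnBr, n-Bu4NI (cat.), DMF, 0 °C to rt
Reagents that add atoms: benzyl bromide, BrCc1ccccc1
Why: Williamson etherification of the 3-alkoxide, as in step 2.

Step 6
Reactants: 7 3,5,7,3',4'-penta-O-benzyl-(+)-catechin
Product: 8 (2R,3S,4S)-4-(2-ethoxyethoxy)-3,5,7,3',4'-penta-O-benzylcatechin (4β ether; 3,4-cis)
Conditions: DDQ (2 equiv), 2-ethoxyethanol (excess), CH2Cl2, rt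
Reagents that add atoms: 2-ethoxyethanol, CCOCCO
Why: DDQ benzylic oxidation removes hydride from C4, which is activated by the ortho and para alkoxy groups of ring A, and the alcohol traps the cation; the 4β ether is expected as the main epimer and its configuration is lost again on ionisation in step 9.

Step 7
Reactants: 8 (2R,3S,4S)-4-(2-ethoxyethoxy)-3,5,7,3',4'-penta-O-benzylcatechin
Product: 9 (2R,3S,4S)-8-bromo-4-(2-ethoxyethoxy)-3,5,7,3',4'-penta-O-benzylcatechin
Conditions: NBS (1.05 equiv), NaHCO3 (solid), CH2Cl2, −78 to −20 °C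
Reagents that add atoms: N-bromosuccinimide, O=C1CCC(=O)N1Br
Why: Electrophilic aromatic bromination at C8, which is favoured further because the C4 substituent pushes the 5-benzyloxy group towards C6; the buffered neutral medium leaves the C4 ether intact.

Step 8
Reactants: 9 (2R,3S,4S)-8-bromo-4-(2-ethoxyethoxy)-3,5,7,3',4'-penta-O-benzylcatechin
Product: 10 (2R,3S,4S)-8-bromo-6-iodo-4-(2-ethoxyethoxy)-3,5,7,3',4'-penta-O-benzylcatechin (middle-unit electrophile)
Conditions: NIS (1.3 equiv), DMF, rt, dark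
Reagents that add atoms: N-iodosuccinimide, O=C1CCC(=O)N1I
Why: Electrophilic aromatic iodination at C6, the only remaining ring A position, which is still activated by three oxygen substituents and more electron-rich than the catechol-type B ring; no acid is used, so the C4 ether survives.

**Dimer**

Step 9
Reactants: 10 (2R,3S,4S)-8-bromo-6-iodo-4-(2-ethoxyethoxy)-3,5,7,3',4'-penta-O-benzylcatechin; 4 8-bromo-3,5,7,3',4'-penta-O-benzyl-(−)-epicatechin
Product: 11 deca-O-benzyl-8-bromo-6-iodocatechin-(4α→6)-8-bromoepicatechin (upper unit 2R,3S with 3,4-trans C4–aryl bond; lower unit 2R,3R)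
Conditions: 4 (3 equiv, excess recovered), TMSOTf (0.5–1 equiv), CH2Cl2, −78 to −40 °C; Et3N quench
Reagents that add atoms: none
Why: TMSOTf ionises the 4-ether to the C4 benzylic cation, which C6 of 4 (its C8 being capped by bromine) attacks from the face anti to the 3-benzyloxy group to give the 3,4-trans (4α) bond, while the two halogens on 10 exclude self-condensation (Lewis acid flavan-4-yl Friedel–Crafts coupling with halogen capping).

**Ring A cinnamyl phosphate**

Step 10
Reactants: 12 2,4,6-trihydroxybenzaldehyde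
Product: 13 4,6-bis(benzyloxy)-2-hydroxybenzaldehyde
Conditions: BnBr (2.1 equiv), K2CO3 (2.2 equiv), DMF, rt
Reagents that add atoms: benzyl bromide, BrCc1ccccc1
Why: Williamson etherification stops at the dibenzyl ether because the last ortho hydroxyl is deactivated by its hydrogen bond to the formyl group, which fixes the ring A substitution pattern without isomers.

Step 11
Reactants: 13 4,6-bis(benzyloxy)-2-hydroxybenzaldehyde
Product: 14 4,6-bis(benzyloxy)-2-(tert-butyldimethylsilyloxy)benzaldehyde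
Conditions: TBSCl, imidazole, DMAP (cat.), DMF, rt to 40 °C
Reagents that add atoms: tert-butyldimethylsilyl chloride, CC(C)(C)[Si](C)(C)Cl
Why: Silylation of the phenol gives a protecting group that is later removed by fluoride without acid.

Step 12
Reactants: 14 4,6-bis(benzyloxy)-2-(tert-butyldimethylsilyloxy)benzaldehyde
Product: 15 ethyl (E)-3-[4,6-bis(benzyloxy)-2-(tert-butyldimethylsilyloxy)phenyl]acrylate
Conditions: Ph3P=CHCO2Et (2 equiv), toluene, 100 °C
Reagents that add atoms: ethyl (triphenylphosphoranylidene)acetate, CCOC(=O)C=P(c1ccccc1)(c1ccccc1)c1ccccc1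
Why: Wittig olefination with a stabilised ylide gives the (E)-cinnamate under neutral conditions that keep the aryl silyl ether.

Step 13
Reactants: 15 ethyl (E)-3-[4,6-bis(benzyloxy)-2-(tert-butyldimethylsilyloxy)phenyl]acrylate
Product: 16 (E)-3-[4,6-bis(benzyloxy)-2-(tert-butyldimethylsilyloxy)phenyl]prop-2-en-1-ol
Conditions: i-Bu2AlH (2.5 equiv), CH2Cl2, −78 °C; aq. potassium sodium tartrate (KNaC4H4O6)
Reagents that add atoms: none
Why: 1,2-Reduction of the conjugated ester by the aluminium hydride gives the allylic alcohol with the alkene geometry retained.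

Step 14
Reactants: 16 (E)-3-[4,6-bis(benzyloxy)-2-(tert-butyldimethylsilyloxy)phenyl]prop-2-en-1-ol
Product: 17 (E)-3-[4,6-bis(benzyloxy)-2-(tert-butyldimethylsilyloxy)phenyl]prop-2-en-1-yl diethyl phosphate
Conditions: ClP(O)(OEt)2, pyridine, DMAP (cat.), CH2Cl2, 0 °C; filtered through Et3N-deactivated silica and used at once
Reagents that add atoms: diethyl chlorophosphate, CCOP(=O)(Cl)OCC
Why: O-Phosphorylation of the primary allylic alcohol gives the leaving group for copper-mediated SN2' substitution; the electron-rich cinnamyl phosphate is ionisation-prone, hence the immediate use.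

**Assembly of the top unit**

Step 15
Reactants: 11 deca-O-benzyl-8-bromo-6-iodocatechin-(4α→6)-8-bromoepicatechin; 17 (E)-3-[4,6-bis(benzyloxy)-2-(tert-butyldimethylsilyloxy)phenyl]prop-2-en-1-yl diethyl phosphate
Product: 19 (R)-3-Dim-3-[4,6-bis(benzyloxy)-2-(tert-butyldimethylsilyloxy)phenyl]prop-1-ene (C3 of the propene is the future C4 of the top unit), via arylmagnesium chloride 18 (not isolated)
Conditions: 11, i-PrMgCl·LiCl (1.05 equiv), THF, −20 to 0 °C; then slow addition to 17 (1.5 equiv), CuBr·SMe2 (10 mol %), L* (12 mol %, pre-treated with EtMgBr), CH2Cl2/THF, −78 to −40 °C; L* = trans-1,3-bis(2-methoxybenzyl)-4,5-diphenylimidazolinium chloride (the enantiomer that delivers 19)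
Reagents that add atoms: none
Why: Iodine–magnesium exchange is selective for the aryl iodide over the two aryl bromides, and the chiral NHC–copper aryl species then adds anti-SN2' to the (E)-allylic phosphate at the aryl-bearing γ-carbon, reductive elimination from the trivalent copper σ-allyl intermediate forming the C4–aryl bond on the alkene face selected by the C2-symmetric ligand (copper-catalysed enantioselective allylic arylation with an aryl Grignard reagent).

Step 16
Reactants: 19 (R)-3-Dim-3-[4,6-bis(benzyloxy)-2-(tert-butyldimethylsilyloxy)phenyl]prop-1-ene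
Product: 20 (S)-2-(1-Dim-prop-2-en-1-yl)-3,5-bis(benzyloxy)phenol (same spatial arrangement at C4; descriptor changes with the silyl group)
Conditions: n-Bu4NF (1.2 equiv), THF, 0 °C
Reagents that add atoms: none
Why: Fluoride cleaves the aryl silyl ether under non-acidic conditions that spare the acid-labile bis(trioxyaryl)methine, the benzyl ethers and the aryl bromides.

Step 17
Reactants: 20 (S)-2-(1-Dim-prop-2-en-1-yl)-3,5-bis(benzyloxy)phenol; 21 3,4-bis(benzyloxy)benzoic acid
Product: 22 (S)-2-(1-Dim-prop-2-en-1-yl)-3,5-bis(benzyloxy)phenyl 3,4-bis(benzyloxy)benzoate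
Conditions: 21 (1.5 equiv), EDC·HCl, DMAP, CH2Cl2, rt
Reagents that add atoms: none
Why: Steglich esterification acylates the hindered phenol through the acylpyridinium ion and so brings in the B ring and C2 as an ester, with no stereocenter at C2.

Step 18
Reactants: 22 (S)-2-(1-Dim-prop-2-en-1-yl)-3,5-bis(benzyloxy)phenyl 3,4-bis(benzyloxy)benzoate
Product: 23 (S)-1-[1-[3,4-bis(benzyloxy)phenyl]vinyloxy]-3,5-bis(benzyloxy)-2-(1-Dim-prop-2-en-1-yl)benzene (aryl 1-arylvinyl ether with the C4 vinyl group)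
Conditions: Cp2Ti(μ-Cl)(μ-CH2)AlMe2 (Tebbe reagent, 2 equiv), pyridine (cat.), THF/toluene, −40 to 0 °C; aq. NaOH quench; basic alumina
Reagents that add atoms: Tebbe reagent Cp2Ti(μ-Cl)(μ-CH2)AlMe2, C[Al-]1(C)C[Ti]([Cl+]1)(C1C=CC=C1)C1C=CC=C1
Why: Tebbe methylenation (titanium methylidene [2+2] addition to the ester carbonyl and cycloreversion) converts aryl benzoates into aryl 1-arylvinyl ethers, and the low temperature with basic work-up keeps the vinyl group and the acid-labile enol ether intact.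

Step 19
Reactants: 23 (S)-1-[1-[3,4-bis(benzyloxy)phenyl]vinyloxy]-3,5-bis(benzyloxy)-2-(1-Dim-prop-2-en-1-yl)benzene
Product: 24 protected trimer with the top unit as (4S)-5,7-bis(benzyloxy)-2-[3,4-bis(benzyloxy)phenyl]-4-Dim-4H-chromene (4-aryl-flav-2-ene)
Conditions: second-generation Grubbs catalyst (H2IMes)(PCy3)Cl2Ru=CHPh (15 mol %), 1,4-benzoquinone (20 mol %), toluene (2 mM), 80 °C, argon sparge
Reagents that add atoms: none
Why: The ruthenium benzylidene first exchanges with the monosubstituted C4 vinyl group, the resulting C3 alkylidene adds intramolecularly across the 1,1-disubstituted enol ether C=C, and cycloreversion of the ruthenacyclobutane releases the methylidene (ethylene after turnover) and leaves the C2=C3 bond. The closest known reaction type is the ester methylenation and ring-closing metathesis route to cyclic aryl enol ethers such as 1-aryl glycals and 4H-chromenes. Ring C of the top unit (O1–C2=C3–C4–C4a–C8a) closes as a six-membered ring by ring-closing metathesis, the ortho placement of the enol ether oxygen and the C4 branch on ring A holding the two alkenes close. No stereocenter is formed, and C4 is carried through because none of its bonds changes. The step needs initiation at the vinyl group, which the steric and electronic deactivation of the α-aryloxystyrene secures, and it needs suppression of ruthenium hydride migration of the vinyl double bond into conjugation with the two C4 aryl groups, for which benzoquinone, high dilution and ethylene removal are used.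

Step 20
Reactants: 24 protected trimer with the top unit as 4-aryl-flav-2-ene
Product: 26 tetradeca-O-benzyl-8,8-dibromo trimer with free top 3-OH (top unit 2R,3S,4S: 2,3-trans and 3,4-trans), via C3-alkylborane 25 (not isolated)
Conditions: BH3·SMe2 (5 equiv), THF, 0 °C to rt; then aq. NaOH, H2O2, 0 °C to rt
Reagents that add atoms: hydrogen peroxide, OO
Why: Syn hydroboration of the enol ether places boron at C3 (β to O1 and away from the aryl-bearing C2) on the face anti to the pseudoaxial C4 aryl group, and oxidation with retention gives the 3-OH trans to the C4 aryl group while the hydrogen delivered to C2 on the same face leaves the B ring cis to it.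

Step 21
Reactants: 26 tetradeca-O-benzyl-8,8-dibromo trimer with free top 3-OH
Product: 27 catechin-(4α→6)-catechin-(4α→6)-epicatechin (CNP0163146.3)
Conditions: H2 (1 atm), Pd(OH)2 on carbon, Et3N (2.2 equiv), THF/MeOH/H2O, rt; Sephadex LH-20
Reagents that add atoms: none
Why: Catalytic hydrogenolysis removes the fourteen benzyl ethers and both aryl bromides in one operation, the amine taking up HBr so that the acid-labile interflavan bonds survive.

**Compound list**

1 | (−)-epicatechin | O[C@@H]1Cc2c(O)cc(O)cc2O[C@@H]1c1ccc(O)c(O)c1 | starting material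
2 | 5,7,3',4'-tetra-O-benzyl-(−)-epicatechin | O[C@@H]1Cc2c(OCc3ccccc3)cc(OCc3ccccc3)cc2O[C@@H]1c1ccc(OCc2ccccc2)c(OCc2ccccc2)c1 | intermediate
3 | 3,5,7,3',4'-penta-O-benzyl-(−)-epicatechin | c1ccccc1CO[C@@H]1Cc2c(OCc3ccccc3)cc(OCc3ccccc3)cc2O[C@@H]1c1ccc(OCc2ccccc2)c(OCc2ccccc2)c1 | intermediate
4 | 8-bromo-3,5,7,3',4'-penta-O-benzyl-(−)-epicatechin | c1ccccc1CO[C@@H]1Cc2c(OCc3ccccc3)cc(OCc3ccccc3)c(Br)c2O[C@@H]1c1ccc(OCc2ccccc2)c(OCc2ccccc2)c1 | intermediate
5 | (+)-catechin | O[C@H]1Cc2c(O)cc(O)cc2O[C@@H]1c1ccc(O)c(O)c1 | starting material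
6 | 5,7,3',4'-tetra-O-benzyl-(+)-catechin | O[C@H]1Cc2c(OCc3ccccc3)cc(OCc3ccccc3)cc2O[C@@H]1c1ccc(OCc2ccccc2)c(OCc2ccccc2)c1 | intermediate
7 | 3,5,7,3',4'-penta-O-benzyl-(+)-catechin | c1ccccc1CO[C@H]1Cc2c(OCc3ccccc3)cc(OCc3ccccc3)cc2O[C@@H]1c1ccc(OCc2ccccc2)c(OCc2ccccc2)c1 | intermediate
8 | (2R,3S,4S)-4-(2-ethoxyethoxy)-3,5,7,3',4'-penta-O-benzylcatechin | c1ccccc1CO[C@H]1[C@@H](OCCOCC)c2c(OCc3ccccc3)cc(OCc3ccccc3)cc2O[C@@H]1c1ccc(OCc2ccccc2)c(OCc2ccccc2)c1 | intermediate
9 | (2R,3S,4S)-8-bromo-4-(2-ethoxyethoxy)-3,5,7,3',4'-penta-O-benzylcatechin | c1ccccc1CO[C@H]1[C@@H](OCCOCC)c2c(OCc3ccccc3)cc(OCc3ccccc3)c(Br)c2O[C@@H]1c1ccc(OCc2ccccc2)c(OCc2ccccc2)c1 | intermediate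
10 | (2R,3S,4S)-8-bromo-6-iodo-4-(2-ethoxyethoxy)-3,5,7,3',4'-penta-O-benzylcatechin | c1ccccc1CO[C@H]1[C@@H](OCCOCC)c2c(OCc3ccccc3)c(I)c(OCc3ccccc3)c(Br)c2O[C@@H]1c1ccc(OCc2ccccc2)c(OCc2ccccc2)c1 | intermediate
11 | deca-O-benzyl-8-bromo-6-iodocatechin-(4α→6)-8-bromoepicatechin | Ic1c(OCc4ccccc4)c(Br)c2c(c1OCc4ccccc4)[C@@H](c1c(OCc4ccccc4)c(Br)c3c(c1OCc4ccccc4)C[C@@H](OCc1ccccc1)[C@@H](c1ccc(OCc4ccccc4)c(OCc4ccccc4)c1)O3)[C@H](OCc1ccccc1)[C@@H](c1ccc(OCc3ccccc3)c(OCc3ccccc3)c1)O2 | intermediate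
12 | 2,4,6-trihydroxybenzaldehyde | O=Cc1c(O)cc(O)cc1O | starting material
13 | 4,6-bis(benzyloxy)-2-hydroxybenzaldehyde | O=Cc1c(O)cc(OCc2ccccc2)cc1OCc1ccccc1 | intermediate
14 | 4,6-bis(benzyloxy)-2-(tert-butyldimethylsilyloxy)benzaldehyde | O=Cc1c(O[Si](C)(C)C(C)(C)C)cc(OCc2ccccc2)cc1OCc1ccccc1 | intermediate
15 | ethyl (E)-3-[4,6-bis(benzyloxy)-2-(tert-butyldimethylsilyloxy)phenyl]acrylate | CCOC(=O)/C=C/c1c(O[Si](C)(C)C(C)(C)C)cc(OCc2ccccc2)cc1OCc1ccccc1 | intermediate
16 | (E)-3-[4,6-bis(benzyloxy)-2-(tert-butyldimethylsilyloxy)phenyl]prop-2-en-1-ol | OC/C=C/c1c(O[Si](C)(C)C(C)(C)C)cc(OCc2ccccc2)cc1OCc1ccccc1 | intermediate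
17 | (E)-3-[4,6-bis(benzyloxy)-2-(tert-butyldimethylsilyloxy)phenyl]prop-2-en-1-yl diethyl phosphate | CCOP(=O)(OCC)OC/C=C/c1c(O[Si](C)(C)C(C)(C)C)cc(OCc2ccccc2)cc1OCc1ccccc1 | intermediate
18 | arylmagnesium chloride of the dimer (Mg at C6 of the catechin unit) | Cl[Mg]c1c(OCc4ccccc4)c(Br)c2c(c1OCc4ccccc4)[C@@H](c1c(OCc4ccccc4)c(Br)c3c(c1OCc4ccccc4)C[C@@H](OCc1ccccc1)[C@@H](c1ccc(OCc4ccccc4)c(OCc4ccccc4)c1)O3)[C@H](OCc1ccccc1)[C@@H](c1ccc(OCc3ccccc3)c(OCc3ccccc3)c1)O2 | intermediate
19 | (R)-3-Dim-3-[4,6-bis(benzyloxy)-2-(tert-butyldimethylsilyloxy)phenyl]prop-1-ene | c1ccccc1COc1cc(OCc2ccccc2)c(c(c1)O[Si](C)(C)C(C)(C)C)[C@H](C=C)c1c(OCc4ccccc4)c(Br)c2c(c1OCc4ccccc4)[C@@H](c1c(OCc4ccccc4)c(Br)c3c(c1OCc4ccccc4)C[C@@H](OCc1ccccc1)[C@@H](c1ccc(OCc4ccccc4)c(OCc4ccccc4)c1)O3)[C@H](OCc1ccccc1)[C@@H](c1ccc(OCc3ccccc3)c(OCc3ccccc3)c1)O2 | intermediate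
20 | (S)-2-(1-Dim-prop-2-en-1-yl)-3,5-bis(benzyloxy)phenol | c1ccccc1COc1cc(OCc2ccccc2)c(c(c1)O)[C@H](C=C)c1c(OCc4ccccc4)c(Br)c2c(c1OCc4ccccc4)[C@@H](c1c(OCc4ccccc4)c(Br)c3c(c1OCc4ccccc4)C[C@@H](OCc1ccccc1)[C@@H](c1ccc(OCc4ccccc4)c(OCc4ccccc4)c1)O3)[C@H](OCc1ccccc1)[C@@H](c1ccc(OCc3ccccc3)c(OCc3ccccc3)c1)O2 | intermediate
21 | 3,4-bis(benzyloxy)benzoic acid | OC(=O)c1ccc(OCc2ccccc2)c(OCc2ccccc2)c1 | starting material
22 | (S)-2-(1-Dim-prop-2-en-1-yl)-3,5-bis(benzyloxy)phenyl 3,4-bis(benzyloxy)benzoate | c1ccccc1COc1cc(OCc2ccccc2)c(c(c1)OC(=O)c1ccc(OCc2ccccc2)c(OCc2ccccc2)c1)[C@H](C=C)c1c(OCc4ccccc4)c(Br)c2c(c1OCc4ccccc4)[C@@H](c1c(OCc4ccccc4)c(Br)c3c(c1OCc4ccccc4)C[C@@H](OCc1ccccc1)[C@@H](c1ccc(OCc4ccccc4)c(OCc4ccccc4)c1)O3)[C@H](OCc1ccccc1)[C@@H](c1ccc(OCc3ccccc3)c(OCc3ccccc3)c1)O2 | intermediate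
23 | (S)-aryl 1-arylvinyl ether with the C4 vinyl group (key-step precursor) | c1ccccc1COc1cc(OCc2ccccc2)c(c(c1)OC(=C)c1ccc(OCc2ccccc2)c(OCc2ccccc2)c1)[C@H](C=C)c1c(OCc4ccccc4)c(Br)c2c(c1OCc4ccccc4)[C@@H](c1c(OCc4ccccc4)c(Br)c3c(c1OCc4ccccc4)C[C@@H](OCc1ccccc1)[C@@H](c1ccc(OCc4ccccc4)c(OCc4ccccc4)c1)O3)[C@H](OCc1ccccc1)[C@@H](c1ccc(OCc3ccccc3)c(OCc3ccccc3)c1)O2 | intermediate
24 | protected trimer with the top unit as (4S)-4-aryl-flav-2-ene (key-step product) | c1ccccc1COc1cc(OCc5ccccc5)c2c(c1)OC(c1ccc(OCc5ccccc5)c(OCc5ccccc5)c1)=C[C@@H]2c1c(OCc4ccccc4)c(Br)c2c(c1OCc4ccccc4)[C@@H](c1c(OCc4ccccc4)c(Br)c3c(c1OCc4ccccc4)C[C@@H](OCc1ccccc1)[C@@H](c1ccc(OCc4ccccc4)c(OCc4ccccc4)c1)O3)[C@H](OCc1ccccc1)[C@@H](c1ccc(OCc3ccccc3)c(OCc3ccccc3)c1)O2 | intermediate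
25 | C3-alkylborane of the top unit (BH2 at C3, trans to the C4 aryl group) | c1ccccc1COc1cc(OCc5ccccc5)c2c(c1)O[C@H](c1ccc(OCc5ccccc5)c(OCc5ccccc5)c1)[C@@H](B)[C@@H]2c1c(OCc4ccccc4)c(Br)c2c(c1OCc4ccccc4)[C@@H](c1c(OCc4ccccc4)c(Br)c3c(c1OCc4ccccc4)C[C@@H](OCc1ccccc1)[C@@H](c1ccc(OCc4ccccc4)c(OCc4ccccc4)c1)O3)[C@H](OCc1ccccc1)[C@@H](c1ccc(OCc3ccccc3)c(OCc3ccccc3)c1)O2 | intermediate
26 | tetradeca-O-benzyl-8,8-dibromo trimer with free top 3-OH | c1ccccc1COc1cc(OCc5ccccc5)c2c(c1)O[C@H](c1ccc(OCc5ccccc5)c(OCc5ccccc5)c1)[C@@H](O)[C@@H]2c1c(OCc4ccccc4)c(Br)c2c(c1OCc4ccccc4)[C@@H](c1c(OCc4ccccc4)c(Br)c3c(c1OCc4ccccc4)C[C@@H](OCc1ccccc1)[C@@H](c1ccc(OCc4ccccc4)c(OCc4ccccc4)c1)O3)[C@H](OCc1ccccc1)[C@@H](c1ccc(OCc3ccccc3)c(OCc3ccccc3)c1)O2 | intermediate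
27 | catechin-(4α→6)-catechin-(4α→6)-epicatechin (CNP0163146.3) | Oc1cc(O)c2c(c1)O[C@H](c1ccc(O)c(O)c1)[C@@H](O)[C@@H]2c1c(O)cc2c(c1O)[C@@H](c1c(O)cc3c(c1O)C[C@@H](O)[C@@H](c1ccc(O)c(O)c1)O3)[C@H](O)[C@@H](c1ccc(O)c(O)c1)O2 | target

**Step count and risks**

Total step count: 21. Longest linear sequence: 13 steps (steps 4 to 9 and 15 to 21, from (+)-catechin).

Steps most likely to fail:

1. Step 15 (SN2' arylation). The γ-carbon is flanked by two ortho oxygen substituents and the aryl nucleophile likewise, so the aryl group may be delivered to the less hindered α-carbon to give the linear cinnamyl product, or the ligand may discriminate the alkene faces poorly. The fallback changes the bond construction so that the congested carbon is attacked as a planar quinone methide by a small nucleophile. It sets out from 13 and 11 and comes back at 20. Phenol 13 is converted with Boc2O, i-Pr2NEt and DMAP into tert-butyl carbonate F1. The arylmagnesium 18, made from 11 as in step 15, is added to the formyl group of F1 at −78 °C. On warming, the magnesium alkoxide takes over the Boc group and loses tert-butyl carbonate to give o-quinone methide F2. CH2=CHMgBr then adds 1,4 to give phenol 20 together with its C4 epimer F3. In this variant C4 is not set by a reagent, so 20 would be separated from F3 by chromatography before step 17.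

2. Step 19 (ring-closing metathesis). Closure onto the hindered, electron-rich 1,1-disubstituted enol ether may be slower than ruthenium hydride migration of the vinyl double bond or than catalyst decay. The fallback replaces olefin–olefin metathesis by an olefinic ester cyclisation with a reduced titanium alkylidene. It sets out from ester 22 and comes back at 24, bypassing 23. With TiCl4, Zn, PbCl2 (cat.), CH3CHBr2 and TMEDA in THF, the titanium ethylidene exchanges with the C4 vinyl group and the resulting C3 titanium alkylidene olefinates the benzoate carbonyl intramolecularly, closing ring C at C2=C3. No compound outside the list is made (F0).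

3. Step 9 (interflavan coupling). Ionisation of the doubly halogenated, congested 4-ether may be slow, and the iodine may be lost or passed on to the electron-rich nucleophile under the Lewis acid. The fallback moves the iodination behind the coupling. It sets out from 9 and 4 and comes back at 11. Monobromide 9 is coupled with excess 4 under TMSOTf in CH2Cl2 at −78 °C to give iodine-free dimer F4, in which C6 of the catechin unit is the only free ring A position. NIS in DMF then iodinates that position to give 11.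

**Further compounds**

F1 | step 15 | tert-butyl 3,5-bis(benzyloxy)-2-formylphenyl carbonate | O=Cc1c(OC(=O)OC(C)(C)C)cc(OCc2ccccc2)cc1OCc1ccccc1
F2 | step 15 | o-quinone methide 3,5-bis(benzyloxy)-6-(Dim-methylidene)cyclohexa-2,4-dien-1-one | O=C1C=C(OCc2ccccc2)C=C(OCc2ccccc2)C1=Cc1c(OCc4ccccc4)c(Br)c2c(c1OCc4ccccc4)[C@@H](c1c(OCc4ccccc4)c(Br)c3c(c1OCc4ccccc4)C[C@@H](OCc1ccccc1)[C@@H](c1ccc(OCc4ccccc4)c(OCc4ccccc4)c1)O3)[C@H](OCc1ccccc1)[C@@H](c1ccc(OCc3ccccc3)c(OCc3ccccc3)c1)O2
F3 | step 15 | C4 epimer of 20, (R)-2-(1-Dim-prop-2-en-1-yl)-3,5-bis(benzyloxy)phenol | c1ccccc1COc1cc(OCc2ccccc2)c(c(c1)O)[C@@H](C=C)c1c(OCc4ccccc4)c(Br)c2c(c1OCc4ccccc4)[C@@H](c1c(OCc4ccccc4)c(Br)c3c(c1OCc4ccccc4)C[C@@H](OCc1ccccc1)[C@@H](c1ccc(OCc4ccccc4)c(OCc4ccccc4)c1)O3)[C@H](OCc1ccccc1)[C@@H](c1ccc(OCc3ccccc3)c(OCc3ccccc3)c1)O2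
F0 | step 19 | none | none
F4 | step 9 | deca-O-benzyl-8-bromocatechin-(4α→6)-8-bromoepicatechin (no iodine) | c1c(OCc4ccccc4)c(Br)c2c(c1OCc4ccccc4)[C@@H](c1c(OCc4ccccc4)c(Br)c3c(c1OCc4ccccc4)C[C@@H](OCc1ccccc1)[C@@H](c1ccc(OCc4ccccc4)c(OCc4ccccc4)c1)O3)[C@H](OCc1ccccc1)[C@@H](c1ccc(OCc3ccccc3)c(OCc3ccccc3)c1)O2
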